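The synthesis rests on disconnecting the C3–C4 bond of the upper pyran ring C. C4 is a methine held between two aryl carbons (C4a of ring A and C8 of the afzelechin ring D) and C3 carries a hydroxyl trans to both neighbours, so this bond can be made as a ring alkene and hydrated afterwards. Ring-closing metathesis of a diene that carries a vinyl group on the C2 stereocentre and a 1,1-diarylethylene joining rings A and D closes ring C as a 4-aryl-2H-chromene in one operation. Hydroboration anti to the C2 aryl group then sets C3 and C4 together.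

Key step: step 10

Remarks on the chemistry:
- (+)-Afzelechin (2R,3S) is taken as a purchasable natural flavan-3-ol; it supplies both stereocentres of the lower unit.
- The (Sa,Sc,Sc) phosphoramidite in step 4 is assumed to give the (S)-ether, by the usual facial preference of this catalyst family; if the sense proves opposite, the antipodal ligand is used.
- The target is fisetinidol-(4α→8)-afzelechin: upper unit 2R,3S,4S (2,3-trans-3,4-trans), lower unit 2R,3S. Rotamers about the C4–C8 axis are conformers and need no control.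

Step 1
Reactants: 1 3,4-bis(benzyloxy)benzaldehyde
Product: 2 ethyl (E)-3-[3,4-bis(benzyloxy)phenyl]prop-2-enoate
Conditions: (EtO)2P(O)CH2CO2Et, NaH, THF, 0 °C → rt
Reagents that add atoms: triethyl phosphonoacetate, CCOC(=O)CP(=O)(OCC)OCC
Why: Horner–Wadsworth–Emmons olefination of an aromatic aldehyde with a stabilised phosphonate anion should give the E-enoate.

Step 2
Reactants: 2 ethyl (E)-3-[3,4-bis(benzyloxy)phenyl]prop-2-enoate
Product: 3 (E)-3-[3,4-bis(benzyloxy)phenyl]prop-2-en-1-ol
Conditions: i-Bu2AlH (2.2 equiv), CH2Cl2, −78 → 0 °C; aq KNaC4H4O6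
Reagents that add atoms: none
Why: 1,2-reduction of the enoate by the aluminium hydride should give the allylic alcohol without touching the alkene or the benzyl ethers.

Step 3
Reactants: 3 (E)-3-[3,4-bis(benzyloxy)phenyl]prop-2-en-1-ol
Product: 4 (E)-3-[3,4-bis(benzyloxy)phenyl]prop-2-en-1-yl methyl carbonate
Conditions: ClCO2Me, pyridine, CH2Cl2, 0 °C
Reagents that add atoms: methyl chloroformate, COC(=O)Cl
Why: O-acylation of the primary allylic alcohol installs the carbonate leaving group needed for ionisation by iridium.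

Step 4
Reactants: 4 (E)-3-[3,4-bis(benzyloxy)phenyl]prop-2-en-1-yl methyl carbonate; 5 1-[4-(benzyloxy)-2-hydroxyphenyl]ethan-1-one
Product: 7 1-[4-(benzyloxy)-2-{[(1S)-1-[3,4-bis(benzyloxy)phenyl]prop-2-en-1-yl]oxy}phenyl]ethan-1-one, via sodium aryloxide 6 (not isolated)
Conditions: 5, NaH, THF, 0 °C; then 4, [Ir(cod)Cl]2 (2 mol%), (Sa,Sc,Sc)-O,O'-(1,1'-binaphthyl-2,2'-diyl) N,N-bis(1-phenylethyl)phosphoramidite (4 mol%), catalyst pre-activated with n-PrNH2, THF, 50 °C
Reagents that add atoms: none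
Why: Iridium-catalysed asymmetric allylic etherification, in which the aryloxide attacks the aryl-substituted terminus of the allyl–iridium intermediate and the cyclometalated iridium–phosphoramidite complex selects the face, should give the branched ether and set the future C2 (S here, 2R in the flavan after the priority change).

Step 5
Reactants: 8 (+)-afzelechin, (2R,3S)-2-(4-hydroxyphenyl)chromane-3,5,7-triol
Product: 9 5,7,4'-tri-O-benzylafzelechin, (2R,3S)-5,7-bis(benzyloxy)-2-[4-(benzyloxy)phenyl]chroman-3-ol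
Conditions: BnBr (3.3 equiv), K2CO3, DMF, 0 °C → rt, N2
Reagents that add atoms: benzyl bromide, BrCc1ccccc1
Why: Williamson etherification with a carbonate base should benzylate the three phenols only and leave the secondary alcohol and both stereocentres untouched.

Step 6
Reactants: 9 5,7,4'-tri-O-benzylafzelechin
Product: 10 3,5,7,4'-tetra-O-benzylafzelechin, (2R,3S)-3,5,7-tris(benzyloxy)-2-[4-(benzyloxy)phenyl]chromane
Conditions: NaH, BnBr, Bu4NI (cat.), DMF, 0 °C → rt
Reagents that add atoms: benzyl bromide, BrCc1ccccc1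
Why: Williamson etherification of the secondary alkoxide masks the last acidic proton before the organometallic step, and makes every protecting group removable in one final hydrogenolysis.

Step 7
Reactants: 10 3,5,7,4'-tetra-O-benzylafzelechin
Product: 11 8-bromo-3,5,7,4'-tetra-O-benzylafzelechin
Conditions: NBS (1.0 equiv), CH2Cl2, −78 °C → rt
Reagents that add atoms: N-bromosuccinimide, O=C1CCC(=O)N1Br
Why: Electrophilic aromatic bromination of the phloroglucinol-type ring should occur at C8, the position favoured in 5,7-di-O-benzylflavan-3-ol ethers, and spare the less electron-rich 4-benzyloxyphenyl ring.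

Step 8
Reactants: 11 8-bromo-3,5,7,4'-tetra-O-benzylafzelechin; 7 1-[4-(benzyloxy)-2-{[(1S)-1-[3,4-bis(benzyloxy)phenyl]prop-2-en-1-yl]oxy}phenyl]ethan-1-one
Product: 14 1-[4-(benzyloxy)-2-{[(1S)-1-[3,4-bis(benzyloxy)phenyl]prop-2-en-1-yl]oxy}phenyl]-1-(3,5,7,4'-tetra-O-benzylafzelechin-8-yl)ethan-1-ol (both carbinol epimers), via aryllithium 12 (not isolated), via arylcerium dichloride 13 (not isolated)
Conditions: 11, n-BuLi, THF, −78 °C; anhydrous CeCl3, −78 °C; then 7, −78 → −20 °C; H2O
Reagents that add atoms: none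
Why: Bromine–lithium exchange followed by transmetalation gives a weakly basic organocerium reagent that should add 1,2 to the enolisable, hindered aryl methyl ketone; the new carbinol centre forms as a mixture that is erased in step 9.

Step 9
Reactants: 14 tertiary diaryl carbinol
Product: 15 8-{1-[4-(benzyloxy)-2-{[(1S)-1-[3,4-bis(benzyloxy)phenyl]prop-2-en-1-yl]oxy}phenyl]ethenyl}-3,5,7,4'-tetra-O-benzylafzelechin (the 1,1-diarylethylene diene)
Conditions: Burgess reagent (MeO2CN(−)SO2N(+)Et3), THF, 50 °C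
Reagents that add atoms: none
Why: Burgess dehydration of the tertiary bis-benzylic alcohol can only eliminate toward the methyl group and runs without acid, so the acid-labile benzylic allylic aryl ether and its stereocentre should survive.

Step 10
Reactants: 15 the 1,1-diarylethylene diene
Product: 16 (2S)-7-(benzyloxy)-2-[3,4-bis(benzyloxy)phenyl]-4-(3,5,7,4'-tetra-O-benzylafzelechin-8-yl)-2H-chromene
Conditions: (H2IMes)Cl2Ru(=CH-C6H4-2-O-i-Pr) (second-generation Hoveyda–Grubbs catalyst, 10 mol%), 1,4-benzoquinone (20 mol%), toluene (5 mM), 60 °C, argon sparge, dark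
Reagents that add atoms: none
Why: The ruthenium alkylidene loads onto the unhindered vinyl group at C3 of 15 and then engages the 1,1-diarylethylene intramolecularly; [2+2] cycloaddition and cycloreversion of the ruthenacyclobutane join C3 to C4 as a ring double bond and release ethylene. The closest known reaction is the ring-closing metathesis of 2-(allyloxy)-α-arylstyrenes to 4-aryl-2H-chromenes. Ring C is closed as a six-membered ring in which both carbons of the new C3=C4 double bond are ring members. No stereocentre is created here: C2 is carried through unchanged from step 4, and the trigonal C3 and C4 become the two remaining stereocentres in step 11 under control of C2. The step needs loading at the vinyl group, cyclisation in preference to dimerisation and no migration of the vinyl double bond toward C2; the difference in hindrance between the two alkenes, high dilution and 1,4-benzoquinone as a scavenger of ruthenium hydrides should secure these. The product is kept at or below 60 °C and away from light so that reversible electrocyclic opening of the 2H-chromene does not erode C2.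

Step 11
Reactants: 16 the 4-aryl-2H-chromene
Product: 18 hepta-O-benzyl fisetinidol-(4α→8)-afzelechin with free upper C3 hydroxyl, (2R,3S,4S)-7-(benzyloxy)-2-[3,4-bis(benzyloxy)phenyl]-4-(3,5,7,4'-tetra-O-benzylafzelechin-8-yl)chroman-3-ol, via alkylborane 17 (not isolated)
Conditions: BH3·THF (5 equiv), THF, 0 °C → rt; then 3 M NaOH, 30% H2O2, 0 °C → rt
Reagents that add atoms: hydrogen peroxide, OO
Why: Hydroboration–oxidation adds H and B syn across C3=C4 from the face opposite the C2 aryl group, with boron at C3 (away from the diaryl-substituted C4) and oxidation with retention, so the C3 hydroxyl should end trans to the C2 aryl and trans to ring D at C4 (2R,3S,4S).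

Step 12
Reactants: 18 hepta-O-benzyl fisetinidol-(4α→8)-afzelechin
Product: 19 fisetinidol-(4α→8)-afzelechin, (2R,3S,4S)-2-(3,4-dihydroxyphenyl)-4-[(2R,3S)-3,5,7-trihydroxy-2-(4-hydroxyphenyl)chroman-8-yl]chromane-3,7-diol
Conditions: H2 (1 atm), Pd(OH)2/C, THF–MeOH, rt; filtration and chromatography on Sephadex LH-20 under argon
Reagents that add atoms: none
Why: Catalytic hydrogenolysis cleaves the six aryl benzyl ethers and the one alkyl benzyl ether under neutral conditions, which should leave the cyclic benzylic C2–O bonds, the interflavan bond and all five stereocentres intact.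

Compound list
1 | 3,4-bis(benzyloxy)benzaldehyde | O=Cc1ccc(OCc2ccccc2)c(OCc2ccccc2)c1 | starting material
2 | ethyl (E)-3-[3,4-bis(benzyloxy)phenyl]prop-2-enoate | CCOC(=O)/C=C/c1ccc(OCc2ccccc2)c(OCc2ccccc2)c1 | intermediate
3 | (E)-3-[3,4-bis(benzyloxy)phenyl]prop-2-en-1-ol | OC/C=C/c1ccc(OCc2ccccc2)c(OCc2ccccc2)c1 | intermediate
4 | (E)-3-[3,4-bis(benzyloxy)phenyl]prop-2-en-1-yl methyl carbonate | COC(=O)OC/C=C/c1ccc(OCc2ccccc2)c(OCc2ccccc2)c1 | intermediate
5 | 1-[4-(benzyloxy)-2-hydroxyphenyl]ethan-1-one | CC(=O)c1ccc(OCc2ccccc2)cc1O | starting material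
6 | sodium 2-acetyl-5-(benzyloxy)phenolate (not isolated) | CC(=O)c1ccc(OCc2ccccc2)cc1[O-].[Na+] | intermediate
7 | 1-[4-(benzyloxy)-2-{[(1S)-1-[3,4-bis(benzyloxy)phenyl]prop-2-en-1-yl]oxy}phenyl]ethan-1-one | CC(=O)c1ccc(OCc2ccccc2)cc1O[C@@H](C=C)c1ccc(OCc2ccccc2)c(OCc2ccccc2)c1 | intermediate
8 | (+)-afzelechin, (2R,3S)-2-(4-hydroxyphenyl)chromane-3,5,7-triol | Oc1ccc([C@H]2Oc3c(c(O)cc(O)c3)C[C@@H]2O)cc1 | starting material
9 | 5,7,4'-tri-O-benzylafzelechin | C(Oc1ccc([C@H]2Oc3c(c(OCc4ccccc4)cc(OCc4ccccc4)c3)C[C@@H]2O)cc1)c1ccccc1 | intermediate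
10 | 3,5,7,4'-tetra-O-benzylafzelechin | C(Oc1ccc([C@H]2Oc3c(c(OCc4ccccc4)cc(OCc4ccccc4)c3)C[C@@H]2OCc2ccccc2)cc1)c1ccccc1 | intermediate
11 | 8-bromo-3,5,7,4'-tetra-O-benzylafzelechin | C(Oc1ccc([C@H]2Oc3c(c(OCc4ccccc4)cc(OCc4ccccc4)c3Br)C[C@@H]2OCc2ccccc2)cc1)c1ccccc1 | intermediate
12 | 8-lithio-3,5,7,4'-tetra-O-benzylafzelechin (not isolated) | C(Oc1ccc([C@H]2Oc3c(c(OCc4ccccc4)cc(OCc4ccccc4)c3[Li])C[C@@H]2OCc2ccccc2)cc1)c1ccccc1 | intermediate
13 | 8-(dichlorocerio)-3,5,7,4'-tetra-O-benzylafzelechin (not isolated) | C(Oc1ccc([C@H]2Oc3c(c(OCc4ccccc4)cc(OCc4ccccc4)c3[Ce](Cl)Cl)C[C@@H]2OCc2ccccc2)cc1)c1ccccc1 | intermediate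
14 | 1-[4-(benzyloxy)-2-{[(1S)-1-[3,4-bis(benzyloxy)phenyl]prop-2-en-1-yl]oxy}phenyl]-1-(3,5,7,4'-tetra-O-benzylafzelechin-8-yl)ethan-1-ol, both carbinol epimers | C(Oc1ccc([C@H]2Oc3c(c(OCc4ccccc4)cc(OCc4ccccc4)c3C(C)(O)c3ccc(OCc4ccccc4)cc3O[C@@H](C=C)c3ccc(OCc4ccccc4)c(OCc4ccccc4)c3)C[C@@H]2OCc2ccccc2)cc1)c1ccccc1 | intermediate
15 | 8-{1-[4-(benzyloxy)-2-{[(1S)-1-[3,4-bis(benzyloxy)phenyl]prop-2-en-1-yl]oxy}phenyl]ethenyl}-3,5,7,4'-tetra-O-benzylafzelechin | C(Oc1ccc([C@H]2Oc3c(c(OCc4ccccc4)cc(OCc4ccccc4)c3C(=C)c3ccc(OCc4ccccc4)cc3O[C@@H](C=C)c3ccc(OCc4ccccc4)c(OCc4ccccc4)c3)C[C@@H]2OCc2ccccc2)cc1)c1ccccc1 | intermediate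
16 | (2S)-7-(benzyloxy)-2-[3,4-bis(benzyloxy)phenyl]-4-(3,5,7,4'-tetra-O-benzylafzelechin-8-yl)-2H-chromene | C(Oc1ccc([C@H]2Oc3c(c(OCc4ccccc4)cc(OCc4ccccc4)c3C3=C[C@@H](c4ccc(OCc5ccccc5)c(OCc5ccccc5)c4)Oc4cc(OCc5ccccc5)ccc34)C[C@@H]2OCc2ccccc2)cc1)c1ccccc1 | intermediate
17 | C3 alkylborane of 16, boron trans to the C2 aryl and cis to H4 (not isolated) | C(Oc1ccc([C@H]2Oc3c(c(OCc4ccccc4)cc(OCc4ccccc4)c3[C@@H]3c4ccc(OCc5ccccc5)cc4O[C@H](c4ccc(OCc5ccccc5)c(OCc5ccccc5)c4)[C@H]3B)C[C@@H]2OCc2ccccc2)cc1)c1ccccc1 | intermediate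
18 | hepta-O-benzyl fisetinidol-(4α→8)-afzelechin, upper C3 hydroxyl free | C(Oc1ccc([C@H]2Oc3c(c(OCc4ccccc4)cc(OCc4ccccc4)c3[C@@H]3c4ccc(OCc5ccccc5)cc4O[C@H](c4ccc(OCc5ccccc5)c(OCc5ccccc5)c4)[C@H]3O)C[C@@H]2OCc2ccccc2)cc1)c1ccccc1 | intermediate
19 | fisetinidol-(4α→8)-afzelechin | Oc1ccc([C@H]2Oc3c(c(O)cc(O)c3[C@@H]3c4ccc(O)cc4O[C@H](c4ccc(O)c(O)c4)[C@H]3O)C[C@@H]2O)cc1 | target

Total step count: 12.
Longest linear sequence: 9 steps (steps 1, 2, 3, 4, 8, 9, 10, 11, 12, from aldehyde 1); the afzelechin branch (steps 5–7) joins at step 8.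

Steps most likely to fail

Step 10 (ring-closing metathesis). The ruthenacyclobutane may fail to form at the twisted, tri-ortho-substituted 1,1-diarylethylene, so the loaded carbene would dimerise or decompose instead; slow turnover also gives time for double-bond migration toward C2. The fallback sets out from 7 and comes back at 16. It keeps the ring closure at C3–C4 but offers the catalyst an unhindered enol ether, and attaches ring D afterwards. Ketone 7 is silylated (TBSOTf, Et3N, CH2Cl2, 0 °C) to the silyl enol ether diene F1. Ring-closing metathesis of F1 (second-generation Grubbs catalyst (H2IMes)(PCy3)Cl2Ru=CHPh, toluene, 60 °C) should give the 4-silyloxy-2H-chromene F2. CsF and PhNTf2 in DME convert F2 into the enol triflate F3. Aryllithium 12 is transmetalated with ZnCl2 to the arylzinc chloride F4, and Negishi coupling of F3 with F4 (Pd2(dba)3, SPhos, THF, 50 °C) gives 16.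

Step 4 (iridium-catalysed etherification). The chelated, electron-poor 2-acetylphenoxide is a weak nucleophile and a fair leaving group, so attack at the unsubstituted allyl terminus or re-ionisation of the branched ether may lower regio- and enantioselectivity. The fallback sets out from 1 and comes back at 7. It makes the stereocentre on the alcohol and forms the aryl ether by substitution at the arene, which leaves the C–O bond of the stereocentre untouched. Vinylmagnesium bromide (THF, 0 °C) adds to 1 to give the racemic allylic alcohol F5. Lipase-catalysed acylation (Novozym 435, vinyl acetate, MTBE, rt) leaves the (S)-alcohol F6 and converts its antipode into the (R)-acetate F7, which is separated. The potassium alkoxide of F6 (KN(SiMe3)2, THF, −20 °C) displaces fluoride from purchased 4-(benzyloxy)-2-fluorobenzonitrile (N#Cc1ccc(OCc2ccccc2)cc1F) by nucleophilic aromatic substitution to give the nitrile ether F8. MeMgBr (THF, 0 °C → rt), followed by mild aqueous NH4Cl/AcOH hydrolysis of the ketimine, gives 7.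

Step 11 (hydroboration–oxidation). Borane may add sluggishly to the alkene shielded by the perpendicular ring D, may place boron at C4, or the β-aryloxy borane may eliminate with opening of ring C. The fallback sets out from 7, passes through F1 and F2 described above, and comes back at 18. It introduces the C3 oxygen by enol ether oxidation and sets C4 by capture of a flavan-4-yl cation. Rubottom oxidation of F2 (dimethyldioxirane, acetone–CH2Cl2, −40 °C; then HF·pyridine) anti to the C2 aryl should give the trans-dihydroflavonol F9. NaBH4 (THF–MeOH, 0 °C) reduces the C4 ketone to the flavan-3,4-diol F10; its C4 configuration is immaterial. BF3·OEt2 (CH2Cl2, −20 °C) ionises F10 at C4, and C8 of 10 (used in excess) attacks the cation anti to the C3 hydroxyl, which gives 18 after separation from minor isomers.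

Further compounds
F1 | step 10 | tert-butyl({1-[4-(benzyloxy)-2-{[(1S)-1-[3,4-bis(benzyloxy)phenyl]prop-2-en-1-yl]oxy}phenyl]ethenyl}oxy)dimethylsilane | C=C(O[Si](C)(C)C(C)(C)C)c1ccc(OCc2ccccc2)cc1O[C@@H](C=C)c1ccc(OCc2ccccc2)c(OCc2ccccc2)c1
F2 | step 10 | (2S)-7-(benzyloxy)-2-[3,4-bis(benzyloxy)phenyl]-4-[(tert-butyldimethylsilyl)oxy]-2H-chromene | CC(C)(C)[Si](C)(C)OC1=C[C@@H](c2ccc(OCc3ccccc3)c(OCc3ccccc3)c2)Oc2cc(OCc3ccccc3)ccc12
F3 | step 10 | (2S)-7-(benzyloxy)-2-[3,4-bis(benzyloxy)phenyl]-2H-chromen-4-yl trifluoromethanesulfonate | FC(F)(F)S(=O)(=O)OC1=C[C@@H](c2ccc(OCc3ccccc3)c(OCc3ccccc3)c2)Oc2cc(OCc3ccccc3)ccc12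
F4 | step 10 | (3,5,7,4'-tetra-O-benzylafzelechin-8-yl)zinc chloride | C(Oc1ccc([C@H]2Oc3c(c(OCc4ccccc4)cc(OCc4ccccc4)c3[Zn]Cl)C[C@@H]2OCc2ccccc2)cc1)c1ccccc1
F5 | step 4 | racemic 1-[3,4-bis(benzyloxy)phenyl]prop-2-en-1-ol | OC(C=C)c1ccc(OCc2ccccc2)c(OCc2ccccc2)c1
F6 | step 4 | (1S)-1-[3,4-bis(benzyloxy)phenyl]prop-2-en-1-ol | O[C@@H](C=C)c1ccc(OCc2ccccc2)c(OCc2ccccc2)c1
F7 | step 4 | (1R)-1-[3,4-bis(benzyloxy)phenyl]prop-2-en-1-yl acetate | CC(=O)O[C@H](C=C)c1ccc(OCc2ccccc2)c(OCc2ccccc2)c1
F8 | step 4 | 4-(benzyloxy)-2-{[(1S)-1-[3,4-bis(benzyloxy)phenyl]prop-2-en-1-yl]oxy}benzonitrile | N#Cc1ccc(OCc2ccccc2)cc1O[C@@H](C=C)c1ccc(OCc2ccccc2)c(OCc2ccccc2)c1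
F9 | step 11 | (2R,3R)-7-(benzyloxy)-2-[3,4-bis(benzyloxy)phenyl]-3-hydroxychroman-4-one | O=C1c2ccc(OCc3ccccc3)cc2O[C@H](c2ccc(OCc3ccccc3)c(OCc3ccccc3)c2)[C@H]1O
F10 | step 11 | (2R,3S)-7-(benzyloxy)-2-[3,4-bis(benzyloxy)phenyl]chromane-3,4-diol, C4 epimers | OC1c2ccc(OCc3ccccc3)cc2O[C@H](c2ccc(OCc3ccccc3)c(OCc3ccccc3)c2)[C@H]1O
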